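**Retrosynthetic overview**

1. Target 17 ⇒ Heck union (C8–C9 of the diene) of the (E)-iodoalkene 15 (cyclohexane half) with the vinyl bromo-oxane 16; both halves come from (S)-linalool 1.
2. 15 ⇐ alkyne 13 (methylalumination, iodination) ⇐ aldehyde 12 (one-carbon homologation).
3. 12 ⇐ bicyclo[3.1.0]hexane-1-carbaldehyde 9 by ring-expanding 1,3-hydrobromination: the cyclopentane ring of 9 becomes the cyclohexane when the fusion bond breaks. Enabling feature: in the carbocycle of 17 the CH that carries the side chain and the CHBr are separated by one CH2, and CHBr adjoins C(CH3)(OH). The ring is thus the HBr adduct across the C1–C5 bond of a 4-hydroxy-4-methylbicyclo[3.1.0]hexane with an acceptor on C1, the cyclopropane CH2 becoming the ring CH2 between the two.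
4. 9 ⇐ 1 by ozonolysis, homologation, enyne ring-closing metathesis, hydroxyl-directed cyclopropanation and ozonolysis; the linalool carbinol carbon becomes C(CH3)(OH) of the ring and relays the other ring stereocentres.
5. Order of ring formation: cyclopentene (step 3), cyclopropane (step 4), cyclohexane by ring expansion (step 6); oxane by bromoetherification (step 9).

Key step: step 6

Assumption: (S)-(+)-linalool of high enantiomeric purity is taken as a purchasable starting material, and 3 is written as the open hydroxy aldehyde although it should exist largely as its five-membered lactol.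

**Route**

Step 1
Reactants: 1 (3S)-3,7-dimethylocta-1,6-dien-3-ol [(S)-linalool]
Product: 3 (4S)-4-hydroxy-4-methylhex-5-enal, via secondary ozonide 2 (not isolated)
Conditions: O3 (1 equiv, dye end point), CH2Cl2, −78 °C; then Me2S, −78 °C → rt
Reagents that add atoms: ozone, [O-][O+]=O
Why: Ozone attacks the electron-rich trisubstituted alkene much faster than the monosubstituted vinyl group (chemoselective ozonolysis with reductive work-up of the ozonide), and the carbinol stereocentre is not involved.

Step 2
Reactants: 3 (4S)-4-hydroxy-4-methylhex-5-enal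
Product: 4 (3S)-3-methylhept-1-en-6-yn-3-ol
Conditions: dimethyl (1-diazo-2-oxopropyl)phosphonate, K2CO3, MeOH, 0 °C → rt
Reagents that add atoms: dimethyl (1-diazo-2-oxopropyl)phosphonate, COP(=O)(OC)C(=[N+]=[N-])C(C)=O
Why: Seyferth–Gilbert homologation in the Ohira–Bestmann variant should convert the aldehyde (or its lactol, which opens under the conditions) into the terminal alkyne without touching the tertiary carbinol.

Step 3
Reactants: 4 (3S)-3-methylhept-1-en-6-yn-3-ol
Product: 5 (1S)-3-ethenyl-1-methylcyclopent-2-en-1-ol
Conditions: RuCl2(=CHPh)(H2IMes)(PCy3) (second-generation Grubbs catalyst, 5 mol %), ethylene (1 atm), CH2Cl2, 25 °C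
Reagents that add atoms: none
Why: Ring-closing enyne metathesis in the exo mode under ethylene should turn the 1,6-enyne into the 1-vinylcyclopentene, the allylic hydroxyl assisting the first carbene exchange; no stereocentre is formed.

Step 4
Reactants: 5 (1S)-3-ethenyl-1-methylcyclopent-2-en-1-ol
Product: 7 (1R,2S,5S)-5-ethenyl-2-methylbicyclo[3.1.0]hexan-2-ol, via ethylzinc alkoxide 6 (not isolated)
Conditions: Et2Zn (2.2 equiv), CH2I2 (2.5 equiv), CH2Cl2, −15 → 0 °C; aq. NH4Cl
Reagents that add atoms: diiodomethane, ICI
Why: In this hydroxyl-directed Simmons–Smith cyclopropanation (Furukawa reagent) the zinc alkoxide should deliver the carbenoid to the proximal trisubstituted alkene of the dienol on the face syn to oxygen, so that both cyclopropane centres (C1, C5) are set cis to the hydroxyl by substrate control and the distal vinyl group is left.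

Step 5
Reactants: 7 (1R,2S,5S)-5-ethenyl-2-methylbicyclo[3.1.0]hexan-2-ol
Product: 9 (1R,4S,5R)-4-hydroxy-4-methylbicyclo[3.1.0]hexane-1-carbaldehyde, via secondary ozonide 8 (not isolated)
Conditions: O3, CH2Cl2, −78 °C; then Me2S, −78 °C → rt
Reagents that add atoms: ozone, [O-][O+]=O
Why: Ozonolysis of the only alkene with reductive work-up should give the bridgehead aldehyde, which has no alpha-hydrogen and therefore cannot enolize or epimerize.

Step 6
Reactants: 9 (1R,4S,5R)-4-hydroxy-4-methylbicyclo[3.1.0]hexane-1-carbaldehyde
Product: 12 (1R,3R,4S)-3-bromo-4-hydroxy-4-methylcyclohexane-1-carbaldehyde, via cyclopropyl iminium bromide 10 (not isolated), via ring-expanded enamine 11 (not isolated)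
Conditions: pyridinium bromide (2 equiv), pyrrolidine (20 mol %), MeCN, 40 °C; then H2O
Reagents that add atoms: pyridinium bromide, [Br-].c1cc[nH+]cc1; water, O
Why: Proposed new method: pyrrolidine condenses with 9 to the cyclopropyl iminium ion 10, bromide adds in a homoconjugate (SN2-type) fashion to C5 with scission of the C1–C5 fusion bond to give the ring-expanded enamine 11, and C-protonation followed by hydrolysis releases 12 and the amine; the closest known reaction types are the iminium-activated opening of cyclopropanecarbaldehydes by halide, the halide-induced opening of cyclopropyl imines in the Cloke rearrangement, the HBr or Me3SiI opening of acylcyclopropanes at the more substituted carbon, and the acid-induced thujane-to-p-menthane ring expansion of sabinene hydrate. No ring is closed: the five-membered ring C1–C5 becomes the six-membered ring when its fusion bond breaks and the cyclopropane CH2 (C6) is taken up between C1 and C5. The C–Br centre is set by substrate control, through inversion at C5 (bromide enters anti to the C1–C5 bond, next to the syn hydroxyl, which can hydrogen-bond it), and this places bromine cis to the tertiary OH; the formyl-bearing centre is set under thermodynamic control by reversible enamine/iminium protonation (CHO equatorial, cis to Br and OH), and the carbinol centre is carried over. The selectivity needed is scission of C1–C5 and not of the external C1–C6 bond: both bonds are conjugated to the iminium, but the opening is reversible under amine catalysis (the primary bromide from C1–C6 scission should reclose by 3-exo-tet enamine alkylation), and with pyridinium as a weak-acid HBr carrier only the strain-free cyclohexane with its equatorial secondary bromide should lie downhill, besides the better stabilization of positive charge at the secondary C5. The buffer is also mild enough to leave the tertiary cyclopropylcarbinyl alcohol un-ionized.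

Step 7
Reactants: 12 (1R,3R,4S)-3-bromo-4-hydroxy-4-methylcyclohexane-1-carbaldehyde
Product: 13 (1S,2R,4R)-2-bromo-4-ethynyl-1-methylcyclohexan-1-ol
Conditions: dimethyl (1-diazo-2-oxopropyl)phosphonate and K2CO3 premixed in MeOH, then 12, 0 °C
Reagents that add atoms: dimethyl (1-diazo-2-oxopropyl)phosphonate, COP(=O)(OC)C(=[N+]=[N-])C(C)=O
Why: Seyferth–Gilbert homologation (Ohira–Bestmann reagent, pre-activated so that carbonyl addition should outrun enolization) gives the alkyne, and the formyl-bearing centre keeps its thermodynamically preferred equatorial configuration.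

Step 8
Reactants: 13 (1S,2R,4R)-2-bromo-4-ethynyl-1-methylcyclohexan-1-ol
Product: 15 (1S,2R,4R)-2-bromo-4-[(1E)-1-iodoprop-1-en-2-yl]-1-methylcyclohexan-1-ol, via alkenylalane 14 (not isolated)
Conditions: AlMe3 (3.5 equiv), Cp2ZrCl2 (0.25 equiv), H2O (1 equiv), CH2Cl2, −25 °C; then I2, THF, −25 → 0 °C; aq. NaHCO3/Na2S2O3, KNaC4H4O6
Reagents that add atoms: trimethylaluminium, C[Al](C)C; iodine, II
Why: Zirconium-catalysed syn-methylalumination of the terminal alkyne (Negishi carboalumination, water-accelerated) should place methyl on the internal and aluminium on the terminal carbon, and iodinolysis with retention gives the (E)-iodoalkene; the hydroxyl is carried as its aluminium alkoxide and no stereocentre is touched.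

Step 9
Reactants: 1 (3S)-3,7-dimethylocta-1,6-dien-3-ol [(S)-linalool]
Product: 16 (3R,6S)-3-bromo-6-ethenyl-2,2,6-trimethyloxane
Conditions: NBS (1.05 equiv), (CF3)2CHOH, 0 °C; chromatographic separation from the C3 epimer
Reagents that add atoms: N-bromosuccinimide, O=C1CCC(=O)N1Br
Why: Bromoetherification (6-endo closure by Markovnikov opening of the bromonium ion at its tertiary carbon by the tertiary hydroxyl) should form the oxane; C6 is the linalool carbinol carbon, whereas the C–Br centre depends on the face of bromonium formation, which the remote carbinol is not expected to control, so that the (3R,6S) isomer has to be separated from its C3 epimer.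

Step 10
Reactants: 15 (1S,2R,4R)-2-bromo-4-[(1E)-1-iodoprop-1-en-2-yl]-1-methylcyclohexan-1-ol; 16 (3R,6S)-3-bromo-6-ethenyl-2,2,6-trimethyloxane
Product: 17 (1S,2R,4R)-2-bromo-4-[(2E,4E)-5-[(2S,5R)-5-bromo-2,6,6-trimethyloxan-2-yl]penta-2,4-dien-2-yl]-1-methylcyclohexan-1-ol (target)
Conditions: Pd(OAc)2 (10 mol %), Bu4NCl, NaHCO3, DMF, 50 °C
Reagents that add atoms: none
Why: In this Heck–Mizoroki vinylation under ligand-free phase-transfer conditions the alkenylpalladium iodide from 15 should add to the terminal carbon of the vinyl group of 16, and syn beta-hydride elimination, possible only towards C9 because C11 is quaternary, gives the (E)-alkene with retention of the (E)-trisubstituted alkene, while the secondary alkyl bromides are inert to zerovalent palladium and no stereocentre is formed.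

**Compound list**

1 | (3S)-3,7-dimethylocta-1,6-dien-3-ol [(S)-linalool] | C=C[C@@](C)(O)CCC=C(C)C | starting material
2 | 3,3-dimethyl-5-[(3S)-3-hydroxy-3-methylpent-4-en-1-yl]-1,2,4-trioxolane (secondary ozonide) | C=C[C@@](C)(O)CCC1OOC(C)(C)O1 | intermediate
3 | (4S)-4-hydroxy-4-methylhex-5-enal | C=C[C@@](C)(O)CCC=O | intermediate
4 | (3S)-3-methylhept-1-en-6-yn-3-ol | C=C[C@@](C)(O)CCC#C | intermediate
5 | (1S)-3-ethenyl-1-methylcyclopent-2-en-1-ol | C=CC1=C[C@@](C)(O)CC1 | intermediate
6 | ethylzinc (1S)-3-ethenyl-1-methylcyclopent-2-en-1-olate | CC[Zn]O[C@@]1(C)CCC(C=C)=C1 | intermediate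
7 | (1R,2S,5S)-5-ethenyl-2-methylbicyclo[3.1.0]hexan-2-ol | C=C[C@@]12CC[C@](C)(O)[C@@H]1C2 | intermediate
8 | 3-[(1R,4S,5R)-4-hydroxy-4-methylbicyclo[3.1.0]hexan-1-yl]-1,2,4-trioxolane (secondary ozonide) | C1OOC(O1)[C@@]23CC[C@](C)(O)[C@@H]2C3 | intermediate
9 | (1R,4S,5R)-4-hydroxy-4-methylbicyclo[3.1.0]hexane-1-carbaldehyde | O=C[C@@]12CC[C@](C)(O)[C@@H]1C2 | intermediate
10 | 1-{[(1R,4S,5R)-4-hydroxy-4-methylbicyclo[3.1.0]hexan-1-yl]methylidene}pyrrolidin-1-ium bromide | [Br-].C1CC[N+](C1)=C[C@@]23CC[C@](C)(O)[C@@H]2C3 | intermediate
11 | (1S,2R)-2-bromo-1-methyl-4-(pyrrolidin-1-ylmethylidene)cyclohexan-1-ol | C1CCN(C1)C=C2CC[C@](C)(O)[C@H](Br)C2 | intermediate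
12 | (1R,3R,4S)-3-bromo-4-hydroxy-4-methylcyclohexane-1-carbaldehyde | O=C[C@@H]1CC[C@](C)(O)[C@H](Br)C1 | intermediate
13 | (1S,2R,4R)-2-bromo-4-ethynyl-1-methylcyclohexan-1-ol | C#C[C@@H]1CC[C@](C)(O)[C@H](Br)C1 | intermediate
14 | {(1E)-2-[(1R,3R,4S)-3-bromo-4-(dimethylalumanyloxy)-4-methylcyclohexyl]prop-1-en-1-yl}dimethylalumane | C[Al](C)/C=C(\C)[C@@H]1CC[C@](C)(O[Al](C)C)[C@H](Br)C1 | intermediate
15 | (1S,2R,4R)-2-bromo-4-[(1E)-1-iodoprop-1-en-2-yl]-1-methylcyclohexan-1-ol | I/C=C(\C)[C@@H]1CC[C@](C)(O)[C@H](Br)C1 | intermediate
16 | (3R,6S)-3-bromo-6-ethenyl-2,2,6-trimethyloxane | C=C[C@]1(C)CC[C@@H](Br)C(C)(C)O1 | intermediate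
17 | (1S,2R,4R)-2-bromo-4-[(2E,4E)-5-[(2S,5R)-5-bromo-2,6,6-trimethyloxan-2-yl]penta-2,4-dien-2-yl]-1-methylcyclohexan-1-ol | C/C(=C\C=C\[C@]1(C)CC[C@@H](Br)C(C)(C)O1)[C@@H]1CC[C@](C)(O)[C@H](Br)C1 | target

**Step count and risks**

Total step count: 10. Longest linear sequence: 9 steps (steps 1–8 and 10).

Steps most likely to fail:

1. Step 6 (proposed new method). Bromide may attack the unhindered cyclopropane CH2 instead of the neopentylic C5, so that the external bond breaks and no ring expansion occurs. The tertiary cyclopropylcarbinyl alcohol may also ionize, or the product may reclose to the cyclopropane during work-up. The fallback gives up the ring expansion and uses only known reactions on a p-menthane from the chiral pool. It cannot branch from an intermediate, so it sets out from no numbered compound but from purchased (1S,2S,4R)-limonene-1,2-diol F1, and it comes back to the route at compound 15. Exhaustive silylation (Me3SiOTf, Et3N) should give the bis(trimethylsilyl) ether F2, and K2CO3 in MeOH at 0 °C should free only the secondary hydroxyl to give the tertiary silyl ether F3. Appel bromination (CBr4, PPh3, 2,6-lutidine) should replace the axial secondary hydroxyl with inversion and give the equatorial bromide F4, the silyl ether preventing epoxide formation. Ozonolysis of the isopropenyl group should give the methyl ketone F5, and boron–Wittig olefination with LiCH(Bpin)2 should give the (E)-alkenylboronate F6. Iododeboronation with N-iodosuccinimide should give the silylated iodoalkene F7, and mild acid (citric acid, MeOH) should remove the silyl group to give 15.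

2. Step 9. Poor facial selectivity of bromonium formation (both C3 epimers expected) and competing 5-exo closure may leave little of the wanted isomer. The fallback sets out from compound 1 and comes back at compound 16; it fixes the bromine-bearing centre by reagent control before ring closure. Shi epoxidation of 1 (fructose-derived ketone catalyst of the appropriate enantiomeric series, KHSO5, K2CO3 buffer) should give the (3S,6S)-epoxide F8. Acid-induced cyclization ((+)-camphorsulfonic acid, CH2Cl2) should give, besides the five-membered oxide, the six-membered alcohol F9 by 6-endo opening with retention at C6, and F9 is separated. Sulfonylation with ClCH2SO2Cl and pyridine should give the chloromethanesulfonate F10, and displacement with LiBr in DMF should give 16 with inversion.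

3. Step 7. Base-induced enolization of the gamma-bromo aldehyde may lead to 3-exo-tet reclosure to 9 or to epimerization before the homologation is complete. The fallback sets out from compound 12 and comes back at compound 13; its first stage is not basic. Corey–Fuchs olefination (CBr4, PPh3, 2,6-lutidine, CH2Cl2, 0 °C) should give the dibromoalkene F11, which can no longer enolize. n-BuLi (3.2 equiv, THF, −78 °C) should then give the lithium acetylide F12 by Fritsch–Buttenberg–Wiechell rearrangement, and protonation gives 13.

**Further compounds**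

F1 | step 6 | (1S,2S,4R)-1-methyl-4-(prop-1-en-2-yl)cyclohexane-1,2-diol (limonene-1,2-diol, purchased) | CC(=C)[C@@H]1CC[C@](C)(O)[C@@H](O)C1
F2 | step 6 | 1,2-bis-O-(trimethylsilyl) ether of F1 | CC(=C)[C@@H]1CC[C@](C)(O[Si](C)(C)C)[C@@H](O[Si](C)(C)C)C1
F3 | step 6 | 1-O-(trimethylsilyl) ether of F1 (tertiary silyl ether, free secondary hydroxyl) | CC(=C)[C@@H]1CC[C@](C)(O[Si](C)(C)C)[C@@H](O)C1
F4 | step 6 | {[(1S,2R,4R)-2-bromo-1-methyl-4-(prop-1-en-2-yl)cyclohexyl]oxy}trimethylsilane | CC(=C)[C@@H]1CC[C@](C)(O[Si](C)(C)C)[C@H](Br)C1
F5 | step 6 | 1-[(1R,3R,4S)-3-bromo-4-methyl-4-(trimethylsilyloxy)cyclohexyl]ethan-1-one | CC(=O)[C@@H]1CC[C@](C)(O[Si](C)(C)C)[C@H](Br)C1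
F6 | step 6 | 2-{(1E)-2-[(1R,3R,4S)-3-bromo-4-methyl-4-(trimethylsilyloxy)cyclohexyl]prop-1-en-1-yl}-4,4,5,5-tetramethyl-1,3,2-dioxaborolane | CC1(C)OB(OC1(C)C)/C=C(\C)[C@@H]2CC[C@](C)(O[Si](C)(C)C)[C@H](Br)C2
F7 | step 6 | {[(1S,2R,4R)-2-bromo-4-[(1E)-1-iodoprop-1-en-2-yl]-1-methylcyclohexyl]oxy}trimethylsilane | I/C=C(\C)[C@@H]1CC[C@](C)(O[Si](C)(C)C)[C@H](Br)C1
F8 | step 9 | (3S)-5-[(2S)-3,3-dimethyloxiran-2-yl]-3-methylpent-1-en-3-ol [(3S,6S)-6,7-epoxylinalool] | C=C[C@@](C)(O)CC[C@@H]1OC1(C)C
F9 | step 9 | (3S,6S)-6-ethenyl-2,2,6-trimethyloxan-3-ol | C=C[C@]1(C)CC[C@H](O)C(C)(C)O1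
F10 | step 9 | (3S,6S)-6-ethenyl-2,2,6-trimethyloxan-3-yl chloromethanesulfonate | C=C[C@]1(C)CC[C@H](OS(=O)(=O)CCl)C(C)(C)O1
F11 | step 7 | (1S,2R,4R)-2-bromo-4-(2,2-dibromoethenyl)-1-methylcyclohexan-1-ol | BrC(Br)=C[C@@H]1CC[C@](C)(O)[C@H](Br)C1
F12 | step 7 | lithium acetylide and lithium alkoxide of 13 | [Li]C#C[C@@H]1CC[C@](C)(O[Li])[C@H](Br)C1
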